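(The readings are calculated with constants of no real substance; noise was put on by code.)

Per hour and in fractions of the charge was the unit the meeting chose for this flask, which holds 0.909 of the coupling partner's charge as starting material, so starting material is its limiting reagent.

| flask | starting material | coupling partner | free catalyst | remark |
|---|---|---|---|---|
| birch | 23 mM | 50.6 mM | 46 µM | run made earlier |
| maple | 92 mM | 50.6 mM | 46 µM | run made earlier |
| flask | 46 mM | 50.6 mM | 46 µM |  |

- birch (time / h: product / %): 0.833: 45.3; 2.50: 100.0; 4.00: 100.2; 6.00: 100.7; 10.0: 99.7
- maple (time / h: product / %): 0.667: 10.2; 1.33: 17.8; 2.50: 29.3; 5.00: 42.7; 10.0: 51.9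

(scatter of a reading: 0.5 percentage points)

1. factor on the rate of making product when 10% of the starting material are converted if free catalyst is charged twice over
2. factor on the rate when 10% of the starting material are converted if free catalyst is charged at 10 µM instead

The first speaker pointed to maple, where product had reached 51.9% by 10.0 h, while the coupling partner charge allows 55.0% there. She took one partner consumed per product formed.

The second speaker proposed treating the loss of partner as pseudo-first-order, although maple holds 4.00 times the starting material of birch. The fraction of the partner charge lost per hour is then the fraction left divided by one time. Birch at 0.833 h reads 3.61 h and maple at 2.50 h reads 3.29 h. Their mean is the capture time, 3.45 h, the hours in which the partner left falls by a factor e at a catalyst charge of 46 µM.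

For this flask at 10% conversion, the partner left is 0.909 of its charge, so she reckoned a loss of 0.264 h⁻¹ of that charge.

The third speaker objected that no run varies the free catalyst. The meeting therefore took it as a guess that the capture time goes inversely with catalyst charge. That makes the factor 2 at the doubled charge, while at 10 µM the capture time is 15.9 h and the factor 0.217.

The forecast gave 2 (1.75 to 2.1) and 0.21 (0.17 to 0.27), holding that “All catalyst steps are linear in catalyst”.

The flask gives 2.00 and 0.217.

    coupling partner + free catalyst → catalyst intermediate A (k = 245 L mol⁻¹ min⁻¹)
    starting material + catalyst intermediate A → catalyst intermediate B (k = 4980 L mol⁻¹ min⁻¹)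
    catalyst intermediate B → by-product + catalyst intermediate C (k = 13.5 min⁻¹)
    catalyst intermediate C ⇌ free catalyst + product (K = 0.0550 M, k = 923 min⁻¹)
    by-product + catalyst intermediate C → spent catalyst (k = 0.102 L mol⁻¹ min⁻¹)
    coupling partner + catalyst intermediate B ⇌ idle complex, settled at all times (K = 10.0 L mol⁻¹)

At 1.50 h in this flask, spent catalyst stands at 0.915% of the catalyst charged. At 0.339 h, when 10% is converted, this flask makes product at 0.259 h⁻¹ in fractions of the partner charge, against the 0.264 h⁻¹ of partner loss reckoned. With 10 µM of catalyst, the capture time of 15.9 h gives 0.0572 h⁻¹, and the factor the flask gives puts the rate of making product at 0.0564 h⁻¹.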